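## Retrosynthetic overview

1. Target 27 ⇐ protected 7-acid 25: one acid step strips the silyl ethers and the acetonide, and the freed C20–OH displaces the C19 auxiliary amide to close the 19,20-δ-lactone (last ring).
2. 25 ⇐ Δ5-enal 22 (Li/NH3 sets H-5β, C6 is equilibrated to 6β, Pinnick oxidation) ⇐ 6-ketone 20 (enol triflate, formylation brings C7).
3. Key step: 20 ⇐ bis(cyclohexenyl) ketone 18 by a Nazarov 4π-electrocyclisation (C9–C10, ring B) whose oxyallyl cation is trapped at C8 by the C13 allylsilane (C8–C15, ring D with the exo-methylene); rings B and D and the C8, C9 and C10 stereocentres form in one operation.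
4. 18 ⇐ ring-A enol triflate 9 + CO + ring-C vinylstannane 17 (carbonylative Stille coupling brings C6).
5. 9 ⇐ 2-methoxybenzoyl chloride (asymmetric Birch reductive methylation sets C4; enolate alkylation brings C20; OsO4 gives the 2β,3β-diol); 17 ⇐ ethyl 3,5-dioxocyclohexanecarboxylate (CBS reduction and stereoconvergent lactonisation set C11/C13; Bunnelle allylsilane synthesis). Ring order: A and C carried in, then B + D together, then the lactone.

Assumption: names use gibberellin numbering with α/β as in the target (C20 α; H-5, H-9 β), and the (S)-auxiliary 2 is taken to give the (R) quaternary centre of 5 in step 2 (if the sense is opposite, the (R)-auxiliary is used and nothing else changes).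

## Route

Step 1
Reactants: 1 2-methoxybenzoyl chloride; 2 (S)-2-(methoxymethyl)pyrrolidine
Product: 3 (2-methoxyphenyl)[(2S)-2-(methoxymethyl)pyrrolidin-1-yl]methanone
Conditions: Et3N, CH2Cl2, 0 °C → rt
Reagents that add atoms: none
Why: N-acylation of the secondary amine by the acid chloride attaches the prolinol-derived auxiliary that will control the C4 quaternary centre.

Step 2
Reactants: 3 (2-methoxyphenyl)[(2S)-2-(methoxymethyl)pyrrolidin-1-yl]methanone
Product: 5 [(1R)-1-methyl-6-oxocyclohex-2-en-1-yl][(2S)-2-(methoxymethyl)pyrrolidin-1-yl]methanone, via enol ether 4 (not isolated)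
Conditions: K, NH3(l)/THF, t-BuOH (1 equiv), −78 °C; MeI, −78 °C; then 1 M aq. HCl, THF, rt
Reagents that add atoms: iodomethane, CI; water, O
Why: Schultz asymmetric Birch reduction–alkylation, in which the chelated amide enolate of the 1,4-dihydroarene is methylated on one face under control of the CH2OMe arm to set quaternary C4, followed by enol ether hydrolysis to the ketone (the remaining C2=C3 alkene cannot conjugate through the quaternary carbon).

Step 3
Reactants: 5 [(1R)-1-methyl-6-oxocyclohex-2-en-1-yl][(2S)-2-(methoxymethyl)pyrrolidin-1-yl]methanone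
Product: 6 [(1R,5RS)-1-methyl-6-oxo-5-({[tri(propan-2-yl)silyl]oxy}methyl)cyclohex-2-en-1-yl][(2S)-2-(methoxymethyl)pyrrolidin-1-yl]methanone
Conditions: LiN(iPr)2, THF, −78 °C; then (iPr)3SiOCH2Cl, −78 → −20 °C
Reagents that add atoms: (triisopropylsiloxy)methyl chloride, ClCO[Si](C(C)C)(C(C)C)C(C)C
Why: Enolate alkylation, in which deprotonation is possible only at C10 (C4 is quaternary) and the reactive α-chloro ether C-alkylates the enolate to bring in C20 already as a silyl-protected carbinol (the new centre is lost in step 4).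

Step 4
Reactants: 6 [(1R,5RS)-1-methyl-6-oxo-5-({[tri(propan-2-yl)silyl]oxy}methyl)cyclohex-2-en-1-yl][(2S)-2-(methoxymethyl)pyrrolidin-1-yl]methanone
Product: 7 (6R)-6-{[(2S)-2-(methoxymethyl)pyrrolidin-1-yl]carbonyl}-6-methyl-2-({[tri(propan-2-yl)silyl]oxy}methyl)cyclohexa-1,4-dien-1-yl trifluoromethanesulfonate
Conditions: KN(SiMe3)2, THF, −78 °C; then PhNTf2, −78 → 0 °C
Reagents that add atoms: N-phenylbis(trifluoromethanesulfonimide), O=S(=O)(N(c1ccccc1)S(=O)(=O)C(F)(F)F)C(F)(F)F
Why: Enol triflate formation, regiospecific because only C10 carries an α-hydrogen, gives the tetrasubstituted C5=C10 alkene; the low temperature suppresses β-elimination of the siloxide.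

Step 5
Reactants: 7 (6R)-6-{[(2S)-2-(methoxymethyl)pyrrolidin-1-yl]carbonyl}-6-methyl-2-({[tri(propan-2-yl)silyl]oxy}methyl)cyclohexa-1,4-dien-1-yl trifluoromethanesulfonate
Product: 8 (4S,5R,6R)-4,5-dihydroxy-6-{[(2S)-2-(methoxymethyl)pyrrolidin-1-yl]carbonyl}-6-methyl-2-({[tri(propan-2-yl)silyl]oxy}methyl)cyclohex-1-en-1-yl trifluoromethanesulfonate
Conditions: OsO4 (2 mol %), N-methylmorpholine N-oxide, acetone/H2O (8:1), rt
Reagents that add atoms: osmium tetroxide, O=[Os](=O)(=O)=O; N-methylmorpholine N-oxide, C[N+]1([O-])CCOCC1; water, O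
Why: Upjohn dihydroxylation is chemoselective for the isolated cis C2=C3 alkene over the electron-poor tetrasubstituted enol triflate, and OsO4 adds to the nearly planar 1,4-diene on the face away from the bulky C4 carboxamide (syn to the C4 methyl), giving the 2β,3β-diol.

Step 6
Reactants: 8 (4S,5R,6R)-4,5-dihydroxy-6-{[(2S)-2-(methoxymethyl)pyrrolidin-1-yl]carbonyl}-6-methyl-2-({[tri(propan-2-yl)silyl]oxy}methyl)cyclohex-1-en-1-yl trifluoromethanesulfonate
Product: 9 acetonide of 8 (2,2-dimethyl-1,3-dioxolane on the cis-4,5-diol; fragment A)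
Conditions: Me2C(OMe)2, pyridinium p-toluenesulfonate (cat.), CH2Cl2, rt
Reagents that add atoms: 2,2-dimethoxypropane, COC(C)(C)OC
Why: Acetalisation of the cis-diol as the five-membered acetonide masks it for the organometallic and Lewis acid steps without touching any stereocentre.

Step 7
Reactants: 10 ethyl 3,5-dioxocyclohexane-1-carboxylate
Product: 11 ethyl 3-iodo-5-oxocyclohex-3-ene-1-carboxylate (racemic)
Conditions: PPh3, I2, Et3N, MeCN, rt → 50 °C
Reagents that add atoms: iodine, II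
Why: β-Iodo enone synthesis from the enolised 1,3-diketone with Ph3P·I2; the two carbonyls are equivalent, so there is no regiochemical issue.

Step 8
Reactants: 11 ethyl 3-iodo-5-oxocyclohex-3-ene-1-carboxylate (racemic)
Product: 12 ethyl (1RS,5S)-5-hydroxy-3-iodocyclohex-3-ene-1-carboxylate (about 1:1 C1 epimers)
Conditions: (R)-2-methyl-CBS-oxazaborolidine [(R)-1-methyl-3,3-diphenyl-tetrahydro-1H,3H-pyrrolo[1,2-c][1,3,2]oxazaborole] (20 mol %), BH3·SMe2, THF, −30 °C; MeOH
Reagents that add atoms: none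
Why: Corey–Bakshi–Shibata reduction, in which the catalyst distinguishes the alkenyl flank from the CH2 flank of the ketone and so sets C11 as (S) in both enantiomers of 11 regardless of the remote ester-bearing centre.

Step 9
Reactants: 12 ethyl (1RS,5S)-5-hydroxy-3-iodocyclohex-3-ene-1-carboxylate
Product: 13 (1R,5S)-3-iodo-6-oxabicyclo[3.2.1]oct-3-en-7-one
Conditions: KOtBu (0.2 equiv), PhMe, 60 °C, 4 Å MS; AcOH quench
Reagents that add atoms: none
Why: Stereoconvergent epimerisation–lactonisation, in which base equilibrates the ester α-carbon (C13) through its enolate and only the cis hydroxy ester can close the bridged γ-lactone, so both epimers of 12 funnel into one enantiomer of 13 with the C11–O and C13–C16 bonds cis.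

Step 10
Reactants: 13 (1R,5S)-3-iodo-6-oxabicyclo[3.2.1]oct-3-en-7-one
Product: 15 (1S,5R)-3-iodo-5-[3-(trimethylsilyl)prop-1-en-2-yl]cyclohex-2-en-1-ol, via bis(silylmethyl) carbinol 14 (not isolated)
Conditions: Me3SiCH2MgCl (5 equiv), CeCl3 (5 equiv), THF, −78 °C → rt; then SiO2, CH2Cl2, rt
Reagents that add atoms: (trimethylsilyl)methylmagnesium chloride, C[Si](C)(C)C[Mg]Cl
Why: Bunnelle allylsilane synthesis, in which double addition of the organocerium reagent to the lactone carbonyl and Peterson elimination of the β-hydroxysilane turn C16 into the 2-(trimethylsilylmethyl)vinyl group (C15, C16, C17) and free the 11-OH with both stereocentres untouched.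

Step 11
Reactants: 15 (1S,5R)-3-iodo-5-[3-(trimethylsilyl)prop-1-en-2-yl]cyclohex-2-en-1-ol
Product: 16 tert-butyl({(1S,5R)-3-iodo-5-[3-(trimethylsilyl)prop-1-en-2-yl]cyclohex-2-en-1-yl}oxy)dimethylsilane
Conditions: TBSCl, imidazole, DMF, rt
Reagents that add atoms: tert-butyldimethylsilyl chloride, CC(C)(C)[Si](C)(C)Cl
Why: Standard silylation of the secondary allylic alcohol gives the bulky ether that later directs the face of the electrocyclisation.

Step 12
Reactants: 16 tert-butyl({(1S,5R)-3-iodo-5-[3-(trimethylsilyl)prop-1-en-2-yl]cyclohex-2-en-1-yl}oxy)dimethylsilane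
Product: 17 tert-butyldimethyl({(1S,5R)-3-(tributylstannyl)-5-[3-(trimethylsilyl)prop-1-en-2-yl]cyclohex-2-en-1-yl}oxy)silane (fragment C)
Conditions: t-BuLi (2.1 equiv), Et2O, −78 °C; then Bu3SnCl, −78 °C → rt
Reagents that add atoms: tributyltin chloride, CCCC[Sn](Cl)(CCCC)CCCC
Why: Iodine–lithium exchange followed by stannylation of the vinyllithium gives the coupling partner with the alkene position retained.

Step 13
Reactants: 9 acetonide of 8 (fragment A); 17 tert-butyldimethyl({(1S,5R)-3-(tributylstannyl)-5-[3-(trimethylsilyl)prop-1-en-2-yl]cyclohex-2-en-1-yl}oxy)silane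
Product: 18 bis(cyclohexenyl) ketone (C6 carbonyl joining C5 of ring A to C8 of ring C)
Conditions: Pd2(dba)3 (5 mol %), AsPh3 (20 mol %), LiCl (3 equiv), CO (3 atm), NMP, 65 °C
Reagents that add atoms: carbon monoxide, [C-]#[O+]
Why: Carbonylative Stille coupling, in which oxidative addition of the vinyl triflate to zerovalent palladium, CO insertion (favoured over direct coupling by the hindrance) and transmetalation/reductive elimination give the cross-conjugated divinyl ketone and bring in C6.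

Step 14
Reactants: 18 bis(cyclohexenyl) ketone
Product: 20 2β,3β-(isopropylidenedioxy)-11β-(tert-butyldimethylsilyloxy)-20-[tri(propan-2-yl)silyloxy]-6-oxo-7-nor-gibberell-16-en-19-oic acid (2S)-2-(methoxymethyl)pyrrolidide, via oxyallyl cation 19 (not isolated)
Conditions: BF3·OEt2 (3 equiv), CH2Cl2, −78 → −40 °C; sat. aq. NaHCO3
Reagents that add atoms: none
Why: Proposed new method: BF3 activation gives a pentadienyl cation whose conrotatory 4π closure forms C9–C10 (H-9 and C20 end trans, i.e. H-9β/C20α) on the face anti to the C11 silyl ether and anti to the C4 carboxamide, and the resulting oxyallyl cation is captured at C8 by the 1,3-diaxial allylsilane with loss of Me3Si to close ring D with its exo-methylene on the β face, so rings B and D form in one operation; the closest known chemistry is the interrupted Nazarov reaction with allylsilane or tethered alkene traps.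

Step 15
Reactants: 20 6-oxo tetracycle
Product: 21 Δ5-enol triflate of 20 (6-trifluoromethanesulfonyloxy-7-nor-gibberella-5,16-diene, otherwise as 20)
Conditions: KN(SiMe3)2, THF, −78 → −40 °C; then N-(5-chloropyridin-2-yl)bis(trifluoromethanesulfonimide) (Comins' reagent), −78 → 0 °C
Reagents that add atoms: Comins' reagent, O=S(=O)(N(c1ccc(Cl)cn1)S(=O)(=O)C(F)(F)F)C(F)(F)F
Why: Enol triflate formation, possible only toward C5 because C8 is quaternary, also erases the uncontrolled C5 centre left by the quench of step 14.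

Step 16
Reactants: 21 Δ5-enol triflate
Product: 22 Δ5-enal (7-oxo-gibberella-5,16-dien-19-oic acid pyrrolidide, protecting groups as in 20)
Conditions: Pd(PPh3)4 (10 mol %), LiCl (3 equiv), CO (3 atm), Bu3SnH (1.3 equiv, slow addition), THF, 55 °C
Reagents that add atoms: carbon monoxide, [C-]#[O+]
Why: Palladium-catalysed reductive carbonylation (formylation) of the vinyl triflate, by CO insertion into the vinylpalladium and hydride transfer from Bu3SnH, installs C7 as the enal.

Step 17
Reactants: 22 Δ5-enal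
Product: 24 5β-H,6β-formyl aldehyde (7-oxo-gibberell-16-en-19-oic acid pyrrolidide, protecting groups as in 20), via 6-epi aldehyde 23 (not isolated)
Conditions: Li (6 equiv), NH3(l)/THF, t-BuOH (1 equiv), −78 °C; isoprene, then NH4Cl; then K2CO3, MeOH, rt
Reagents that add atoms: none
Why: Dissolving-metal (Birch-type) conjugate reduction, in which the C5 carbanion is protonated from the β face, away from the axial C19 carboxamide and C20 on the α face (trans A/B fusion), and base equilibration of the enolisable aldehyde then places the formyl group on the less hindered β face at C6.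

Step 18
Reactants: 24 5β-H,6β-formyl aldehyde
Product: 25 2β,3β-(isopropylidenedioxy)-11β-(tert-butyldimethylsilyloxy)-20-[tri(propan-2-yl)silyloxy]-gibberell-16-ene-7,19-dioic acid 19-[(2S)-2-(methoxymethyl)pyrrolidide]
Conditions: NaClO2, NaH2PO4, 2-methyl-2-butene, t-BuOH/H2O, 0 °C → rt
Reagents that add atoms: sodium chlorite, [Na+].[O-]Cl=O
Why: Pinnick oxidation converts the hindered aldehyde to the acid without epimerisation at C6 and, with the hypochlorite scavenger, without touching the exocyclic alkene.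

Step 19
Reactants: 25 protected 7-acid 19-pyrrolidide
Product: 27 CNP0302900.3 (2β,3β,11β-trihydroxy-gibberell-16-ene-7,19-dioic acid 19,20-lactone), via seco hydroxy amide 26 (not isolated)
Conditions: 48% aq. HF, MeCN, 0 °C → rt; then TsOH·H2O, MeCN/H2O, 45 °C
Reagents that add atoms: none
Why: Acid cleaves both silyl ethers and the acetonide, and the freed C20 hydroxyl, held 1,3-diaxial to the C19 carboxamide, expels the auxiliary by acid-catalysed N→O acyl transfer (lactonisation) to close the δ-lactone with no stereocentre touched.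

## Compound list

1 | 2-methoxybenzoyl chloride | COc1ccccc1C(Cl)=O | starting material
2 | (S)-2-(methoxymethyl)pyrrolidine | COC[C@@H]1CCCN1 | starting material
3 | (2-methoxyphenyl)[(2S)-2-(methoxymethyl)pyrrolidin-1-yl]methanone | COc1ccccc1C(=O)N1CCC[C@H]1COC | intermediate
4 | [(1R)-2-methoxy-1-methylcyclohexa-2,5-dien-1-yl][(2S)-2-(methoxymethyl)pyrrolidin-1-yl]methanone (enol ether, not isolated) | COC1=CCC=C[C@@]1(C)C(=O)N1CCC[C@H]1COC | intermediate
5 | [(1R)-1-methyl-6-oxocyclohex-2-en-1-yl][(2S)-2-(methoxymethyl)pyrrolidin-1-yl]methanone | O=C1CCC=C[C@@]1(C)C(=O)N1CCC[C@H]1COC | intermediate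
6 | [(1R,5RS)-1-methyl-6-oxo-5-({[tri(propan-2-yl)silyl]oxy}methyl)cyclohex-2-en-1-yl][(2S)-2-(methoxymethyl)pyrrolidin-1-yl]methanone (C5 epimers, centre left open) | CC(C)[Si](OCC1C(=O)[C@](C)(C(=O)N2CCC[C@H]2COC)C=CC1)(C(C)C)C(C)C | intermediate
7 | (6R)-6-{[(2S)-2-(methoxymethyl)pyrrolidin-1-yl]carbonyl}-6-methyl-2-({[tri(propan-2-yl)silyl]oxy}methyl)cyclohexa-1,4-dien-1-yl trifluoromethanesulfonate | CC(C)[Si](OCC1=C(OS(=O)(=O)C(F)(F)F)[C@](C)(C(=O)N2CCC[C@H]2COC)C=CC1)(C(C)C)C(C)C | intermediate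
8 | (4S,5R,6R)-4,5-dihydroxy-6-{[(2S)-2-(methoxymethyl)pyrrolidin-1-yl]carbonyl}-6-methyl-2-({[tri(propan-2-yl)silyl]oxy}methyl)cyclohex-1-en-1-yl trifluoromethanesulfonate | CC(C)[Si](OCC1=C(OS(=O)(=O)C(F)(F)F)[C@](C)(C(=O)N2CCC[C@H]2COC)[C@@H](O)[C@@H](O)C1)(C(C)C)C(C)C | intermediate
9 | acetonide of 8 (cis-fused 2,2-dimethyl-1,3-dioxolane on the 4,5-diol, configuration as in 8; fragment A) | CC(C)[Si](OCC1=C(OS(=O)(=O)C(F)(F)F)[C@](C)(C(=O)N2CCC[C@H]2COC)[C@H]3OC(C)(C)O[C@H]3C1)(C(C)C)C(C)C | intermediate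
10 | ethyl 3,5-dioxocyclohexane-1-carboxylate | CCOC(=O)C1CC(=O)CC(=O)C1 | starting material
11 | ethyl 3-iodo-5-oxocyclohex-3-ene-1-carboxylate (racemic) | CCOC(=O)C1CC(I)=CC(=O)C1 | intermediate
12 | ethyl (1RS,5S)-5-hydroxy-3-iodocyclohex-3-ene-1-carboxylate (C1 epimers, centre left open) | CCOC(=O)C1CC(I)=C[C@@H](O)C1 | intermediate
13 | (1R,5S)-3-iodo-6-oxabicyclo[3.2.1]oct-3-en-7-one | O=C1O[C@@H]2C=C(I)C[C@H]1C2 | intermediate
14 | 2-[(1R,5S)-5-hydroxy-3-iodocyclohex-3-en-1-yl]-1,3-bis(trimethylsilyl)propan-2-ol (not isolated) | IC1=C[C@@H](O)C[C@H](C1)C(O)(C[Si](C)(C)C)C[Si](C)(C)C | intermediate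
15 | (1S,5R)-3-iodo-5-[3-(trimethylsilyl)prop-1-en-2-yl]cyclohex-2-en-1-ol | IC1=C[C@@H](O)C[C@H](C1)C(=C)C[Si](C)(C)C | intermediate
16 | tert-butyl({(1S,5R)-3-iodo-5-[3-(trimethylsilyl)prop-1-en-2-yl]cyclohex-2-en-1-yl}oxy)dimethylsilane | IC1=C[C@@H](O[Si](C)(C)C(C)(C)C)C[C@H](C1)C(=C)C[Si](C)(C)C | intermediate
17 | tert-butyldimethyl({(1S,5R)-3-(tributylstannyl)-5-[3-(trimethylsilyl)prop-1-en-2-yl]cyclohex-2-en-1-yl}oxy)silane (fragment C) | CCCC[Sn](CCCC)(CCCC)C1=C[C@@H](O[Si](C)(C)C(C)(C)C)C[C@H](C1)C(=C)C[Si](C)(C)C | intermediate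
18 | bis(cyclohexenyl) ketone: ring A of 9 with the OTf replaced by the C6 carbonyl, which is also bonded to C8 of ring C of 17 in place of SnBu3; all stereocentres as in 9 and 17 | CC(C)[Si](OCC1=C(C(=O)C2=C[C@@H](O[Si](C)(C)C(C)(C)C)C[C@H](C2)C(=C)C[Si](C)(C)C)[C@](C)(C(=O)N3CCC[C@H]3COC)[C@H]4OC(C)(C)O[C@H]4C1)(C(C)C)C(C)C | intermediate
19 | BF3-bound oxyallyl cation (rings A, B, C; C9–C10 formed with H-9β and C20 α; cation over C5–C6–C8; allylsilane still free; not isolated) | C=C(C[Si](C)(C)C)[C@H]1C[C+]2C(O[B-](F)(F)F)=C3[C@](C)(C(=O)N4CCC[C@H]4COC)[C@H]5OC(C)(C)O[C@H]5C[C@@]3(CO[Si](C(C)C)(C(C)C)C(C)C)[C@@H]2[C@@H](O[Si](C)(C)C(C)(C)C)C1 | intermediate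
20 | 2β,3β-(isopropylidenedioxy)-11β-(tert-butyldimethylsilyloxy)-20-[tri(propan-2-yl)silyloxy]-6-oxo-7-nor-gibberell-16-en-19-oic acid (2S)-2-(methoxymethyl)pyrrolidide (5β-H drawn; the C5 epimer is equally usable) | C=C1C[C@]23C[C@H]1C[C@H](O[Si](C)(C)C(C)(C)C)[C@H]2[C@]4(CO[Si](C(C)C)(C(C)C)C(C)C)C[C@@H]5OC(C)(C)O[C@@H]5[C@@](C)(C(=O)N6CCC[C@H]6COC)[C@H]4C3=O | intermediate
21 | Δ5-enol triflate of 20 (6-trifluoromethanesulfonyloxy-7-nor-gibberella-5,16-diene; other groups as in 20) | C=C1C[C@]23C[C@H]1C[C@H](O[Si](C)(C)C(C)(C)C)[C@H]2[C@]4(CO[Si](C(C)C)(C(C)C)C(C)C)C[C@@H]5OC(C)(C)O[C@@H]5[C@@](C)(C(=O)N6CCC[C@H]6COC)C4=C3OS(=O)(=O)C(F)(F)F | intermediate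
22 | Δ5-enal: 7-oxo-gibberella-5,16-dien-19-oic acid pyrrolidide (other groups as in 20) | C=C1C[C@]23C[C@H]1C[C@H](O[Si](C)(C)C(C)(C)C)[C@H]2[C@]4(CO[Si](C(C)C)(C(C)C)C(C)C)C[C@@H]5OC(C)(C)O[C@@H]5[C@@](C)(C(=O)N6CCC[C@H]6COC)C4=C3C=O | intermediate
23 | 5β-H,6α-formyl (6-epi) aldehyde, main kinetic epimer (not isolated) | C=C1C[C@]23C[C@H]1C[C@H](O[Si](C)(C)C(C)(C)C)[C@H]2[C@]4(CO[Si](C(C)C)(C(C)C)C(C)C)C[C@@H]5OC(C)(C)O[C@@H]5[C@@](C)(C(=O)N6CCC[C@H]6COC)[C@H]4[C@H]3C=O | intermediate
24 | 5β-H,6β-formyl aldehyde: 7-oxo-gibberell-16-en-19-oic acid pyrrolidide (other groups as in 20) | C=C1C[C@]23C[C@H]1C[C@H](O[Si](C)(C)C(C)(C)C)[C@H]2[C@]4(CO[Si](C(C)C)(C(C)C)C(C)C)C[C@@H]5OC(C)(C)O[C@@H]5[C@@](C)(C(=O)N6CCC[C@H]6COC)[C@H]4[C@@H]3C=O | intermediate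
25 | 2β,3β-(isopropylidenedioxy)-11β-(tert-butyldimethylsilyloxy)-20-[tri(propan-2-yl)silyloxy]-gibberell-16-ene-7,19-dioic acid 19-[(2S)-2-(methoxymethyl)pyrrolidide] | C=C1C[C@]23C[C@H]1C[C@H](O[Si](C)(C)C(C)(C)C)[C@H]2[C@]4(CO[Si](C(C)C)(C(C)C)C(C)C)C[C@@H]5OC(C)(C)O[C@@H]5[C@@](C)(C(=O)N6CCC[C@H]6COC)[C@H]4[C@@H]3C(=O)O | intermediate
26 | 2β,3β,11β,20-tetrahydroxy-gibberell-16-ene-7,19-dioic acid 19-[(2S)-2-(methoxymethyl)pyrrolidide] (not isolated) | C=C1C[C@]23C[C@H]1C[C@H](O)[C@H]2[C@]4(CO)C[C@H](O)[C@H](O)[C@@](C)(C(=O)N5CCC[C@H]5COC)[C@H]4[C@@H]3C(=O)O | intermediate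
27 | CNP0302900.3: 2β,3β,11β-trihydroxy-gibberell-16-ene-7,19-dioic acid 19,20-lactone | C=C1C[C@]23C[C@H]1C[C@H](O)[C@H]2[C@]12COC(=O)[C@](C)([C@@H](O)[C@@H](O)C1)[C@H]2[C@@H]3C(=O)O | target

## Step count and weak points

Total step count: 19. Longest linear sequence: 13 steps (steps 1–6 then 13–19; the ring-C branch, steps 7–12 then 13–19, is equally long).

Steps most likely to fail:

Step 14 (electrocyclisation/allylsilane cascade). The closure has to build quaternary C10 next to a fully substituted C5, and it competes with direct Sakurai attack of the allylsilane on C9 of the activated enone and with Wagner–Meerwein shifts of the oxyallyl cation. The fallback sets out from 18 and comes back at 22. (Methoxymethoxy)methyllithium (from Bu3SnCH2OCH2OMe and n-BuLi, THF, −78 °C) adds to the ketone to give the tertiary bis-allylic carbinol F1. Trifluoroacetic acid in CH2Cl2 at −40 °C ionises it to a pentadienyl cation with no electrophilic enone present beforehand; this closes in the same conrotatory sense and is trapped at C8 by the allylsilane, giving the Δ5 tetracycle with C7 already in place as its methoxymethyl ether F2. ZnBr2/n-PrSH frees the allylic alcohol F3, and MnO2 oxidises it to 22, so steps 15 and 16 are not needed.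

Step 13 (carbonylative Stille coupling). The triflate is tetrasubstituted and flanked by a quaternary carbon, so oxidative addition and transmetalation may be slow or CO-free coupling may intrude. The fallback sets out from 9 and 16 and comes back at 18. Formylation of 9 (Pd(PPh3)4, CO, Bu3SnH, THF) gives the ring-A enal F4. The vinyllithium made from 16 with t-BuLi adds to it to give the bis-allylic alcohol F5, which Dess–Martin periodinane oxidises to 18.

Step 5 (facial selectivity of the dihydroxylation). OsO4 may add on the carboxamide face if the amide is not the face-determining group. The fallback sets out from 7 and comes back at 8. Woodward cis-hydroxylation (I2, AgOAc, wet AcOH) delivers both oxygens to the face opposite to the one first attacked by the electrophile and gives the hydroxy acetate F6 (either regioisomer serves). K2CO3/MeOH then hydrolyses it to 8.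

Further compounds

F1 | step 14 | tertiary bis-allylic carbinol from 18 (C6 bears OH and CH2OCH2OMe; carbinol centre left open) | CC(C)[Si](OCC1=C(C(O)(COCOC)C2=C[C@@H](O[Si](C)(C)C(C)(C)C)C[C@H](C2)C(=C)C[Si](C)(C)C)[C@](C)(C(=O)N3CCC[C@H]3COC)[C@H]4OC(C)(C)O[C@H]4C1)(C(C)C)C(C)C
F2 | step 14 | 7-(methoxymethoxy)-gibberella-5,16-dien-19-oic acid pyrrolidide (other groups as in 20) | C=C1C[C@]23C[C@H]1C[C@H](O[Si](C)(C)C(C)(C)C)[C@H]2[C@]4(CO[Si](C(C)C)(C(C)C)C(C)C)C[C@@H]5OC(C)(C)O[C@@H]5[C@@](C)(C(=O)N6CCC[C@H]6COC)C4=C3COCOC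
F3 | step 14 | 7-hydroxy-gibberella-5,16-dien-19-oic acid pyrrolidide (allylic alcohol; other groups as in 20) | C=C1C[C@]23C[C@H]1C[C@H](O[Si](C)(C)C(C)(C)C)[C@H]2[C@]4(CO[Si](C(C)C)(C(C)C)C(C)C)C[C@@H]5OC(C)(C)O[C@@H]5[C@@](C)(C(=O)N6CCC[C@H]6COC)C4=C3CO
F4 | step 13 | ring-A enal (9 with CHO in place of OTf) | CC(C)[Si](OCC1=C(C=O)[C@](C)(C(=O)N2CCC[C@H]2COC)[C@H]3OC(C)(C)O[C@H]3C1)(C(C)C)C(C)C
F5 | step 13 | bis-allylic alcohol (18 with CH(OH) in place of the ketone; carbinol centre left open) | CC(C)[Si](OCC1=C(C(O)C2=C[C@@H](O[Si](C)(C)C(C)(C)C)C[C@H](C2)C(=C)C[Si](C)(C)C)[C@](C)(C(=O)N3CCC[C@H]3COC)[C@H]4OC(C)(C)O[C@H]4C1)(C(C)C)C(C)C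
F6 | step 5 | hydroxy acetate of 8 (5-O-acetyl isomer drawn) | CC(C)[Si](OCC1=C(OS(=O)(=O)C(F)(F)F)[C@](C)(C(=O)N2CCC[C@H]2COC)[C@@H](OC(C)=O)[C@@H](O)C1)(C(C)C)C(C)C
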